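All runs stem from a simulated flask for an exercise; noise was put on by code.

Start with the easy case: a catalyst with no preference uses two mirror-image substrates alike, so a racemate stays a racemate and what is left shows no excess. Here the free catalyst is single-handed, and a partner is charged with the two substrates.

| flask | left-handed substrate | right-handed substrate | partner | protic impurity | free catalyst | remark | time |
|---|---|---|---|---|---|---|---|
| zeta | 0.050 M | 0.050 M | 1 equiv | 1 mM | 22 mol% | run made earlier |  |
| delta | 0.025 M | 0.025 M | 1 equiv | 1 mM | 15 mol% | run made earlier |  |
| red | 0.050 M | 0.050 M | 1.00 equiv | 1.00 mM | 15 mol% |  | 10 min |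
| ochre | 0.050 M | 0.050 M | 1.00 equiv | 0.250 mM | 15 mol% |  | 10 min |

- zeta (time / min: right-handed substrate / %, left-handed substrate / %, left-handed product / %): 0.500: 46.8, 43.6, 6.7; 0.667: 46.2, 41.4, 8.6; 1.00: 44.6, 39.8, 10.1; 1.50: 43.5, 36.5, 12.9; 2.50: 42.9, 34.4, 15.9; 4.00: 41.2, 32.2, 17.6; 6.00: 40.3, 31.3, 18.1
- delta (time / min: right-handed substrate / %, left-handed substrate / %, left-handed product / %): 0.500: 49.7, 48.5, 1.0; 0.667: 49.4, 48.5, 1.6; 1.00: 49.4, 47.4, 3.1; 1.50: 48.7, 47.2, 3.3; 2.50: 47.9, 46.3, 4.6; 4.00: 47.6, 45.2, 5.1; 6.00: 47.2, 44.3, 5.5

(each reading ± 0.3 percentage points)

- the winner by excess of right-handed substrate over left-handed substrate among what is left of the two; "neither" if no more than 2 percentage points parts them (red / ochre / neither)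
- excess of right-handed substrate over left-handed substrate among what is left of the two at the end, red
- excess of right-handed substrate over left-handed substrate among what is left of the two at the end, ochre

- free catalyst is single-handed; left-handed substrate and right-handed substrate are mirror images of each other, charged as a racemate, each of them at the stated concentration
- the earlier runs were read with a standard deviation of 0.3 percentage points
- an excess is below zero if the other one leads
- no earlier run changes the charge of protic impurity; that part of a forecast is a guess

At first the earlier runs seem to disagree. At 6.00 min, zeta shows an excess of right-handed substrate of 12.6%, but delta shows 3.17%, far less than zeta. Has the same catalyst lost its preference? Excess also counts how far a flask has gone, so use a better ruler. If each substrate is used in proportion to its own amount, with the same partner and catalyst acting on both, the logarithms of the fractions left keep a fixed ratio however partner and catalyst fade. Divide the logarithm of the left-handed fraction left by that of the right-handed fraction left: zeta gives 2.17 and delta 2.10. This ratio is the selectivity factor, and 1 is the zero of its scale, the catalyst without preference. The readings show about the same preference in both runs, and delta had simply gone less far by then, with 88.6% of its left-handed substrate left against 62.6% in zeta.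

My own reckoning for red assumes that the logarithm of the left-handed fraction scales with catalyst, 15 mol% against 22 mol% in zeta. That leaves 72.7% of the left-handed substrate. The selectivity factor then leaves 86.3% of the right-handed substrate, an excess of 8.59%. No earlier run moves the impurity, so I guess the same for ochre.

The forecast says 8.7% for red, 9.8% for ochre and neither as the winner, on this ground: “Both runs stall early, so the catalyst dies and the reaction doesn't run out of substrate”. Its figure for ochre is higher than my guess of 8.59%.

The flasks give 10.6% for red and 10.7% for ochre, so the answer to the first question is neither, as forecast.

    2 partner → homo dimer (k = 0.0140 L mol⁻¹ s⁻¹)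
    partner + free catalyst + left-handed substrate → free catalyst + left-handed product (k = 11.0 L² mol⁻² s⁻¹)
    partner + free catalyst + right-handed substrate → free catalyst + right-handed product (k = 4.90 L² mol⁻² s⁻¹)
    partner + protic impurity → quenched reagent (k = 1.70 L mol⁻¹ s⁻¹)
    free catalyst → spent catalyst (k = 0.00640 s⁻¹)

At 10.0 min, red keeps 68% of its left-handed substrate, and the selectivity factor 2.17 turns that into an excess of 10.4%. In a neighbouring flask, red with 6 mol% of free catalyst, 83% of the left-handed substrate left turns into 4.95%, and that flask gives 5.08%. Red has nearly come to rest as far as the excess goes: free catalyst is down to 2.15% of its charge, and ten times the time leaves the excess at 10.7%. The partner is still moving, though: by 100 min homo dimer has grown from 0.00482 M to 0.0102 M, and partner has dropped by 22 percentage points, to 9.25% of its charge.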